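**Retrosynthetic overview**

- The target is a 1,2-diarylpropane-1,3-diol. C1 (the carbinol carbon) is benzylic and para to the C4 oxygen of ring A (the 4-hydroxy-3-methoxyphenyl ring), and the oxygen on C3 (the CH2OH carbon) lies 1,3 to it. The C1–O bond is therefore cut last and made by anodic removal of the C1 hydrogen, with the oxygen delivered from a tert-butyl carbonate on the C3 oxygen. This closes a 1,3-dioxan-2-one, the only ring formed in the route, which is opened again afterwards.
- The C2 stereocentre, which carries ring B (the 4-hydroxy-3,5-dimethoxyphenyl ring), is set earlier by asymmetric hydrogenation of the C1=C2 bond of an (E)-2,3-diarylacrylic acid. C2 then directs C1 in the ring closure.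
- The C1=C2 bond comes from a Perkin condensation of O-silylated vanillin with the O-pivaloylated arylacetic acid. The acyl group on the ring B oxygen keeps ring A the more easily oxidised ring.
- Endgame: methanolysis of carbonate and pivalate while ring A is still silylated, then fluoride.

Key step: step 7

Assumption: (R)-BINAP is assigned to the (S)-acid by analogy with the facial preference of this catalyst family for 2-alkyl-2-alkenoic acids; should the hydrogenation favour the other face, (S)-BINAP is used and nothing else changes.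

**Route**

Step 1
Reactants: 1 vanillin
Product: 2 3-methoxy-4-(triisopropylsilyloxy)benzaldehyde
Conditions: TIPSCl, imidazole, DMF, rt
Reagents that add atoms: triisopropylsilyl chloride, CC(C)[Si](Cl)(C(C)C)C(C)C
Why: O-silylation of the phenol with a silyl chloride and imidazole is routine, and the bulky triisopropylsilyl ether keeps the ring A oxygen electron-releasing and should survive the later basic, reductive and anodic steps.

Step 2
Reactants: 3 4-hydroxy-3,5-dimethoxyphenylacetic acid
Product: 4 2-(3,5-dimethoxy-4-pivaloyloxyphenyl)acetic acid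
Conditions: PivCl, NaOH, H2O/THF, 0 °C; then 1 M HCl
Reagents that add atoms: pivaloyl chloride, CC(C)(C)C(Cl)=O
Why: Schotten–Baumann acylation, in which the phenoxide is far more nucleophilic than the carboxylate and any mixed anhydride is hydrolysed in the same medium; the hindered pivalate lowers the electron density of ring B for step 7.

Step 3
Reactants: 2 3-methoxy-4-(triisopropylsilyloxy)benzaldehyde, 4 2-(3,5-dimethoxy-4-pivaloyloxyphenyl)acetic acid
Product: 7 (E)-2-(3,5-dimethoxy-4-pivaloyloxyphenyl)-3-(3-methoxy-4-triisopropylsilyloxyphenyl)acrylic acid, via arylacetic acetic mixed anhydride 5 (not isolated), via acrylic acetic mixed anhydride 6 (not isolated)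
Conditions: Ac2O, Et3N, 110 °C; then H2O/THF, 50 °C
Reagents that add atoms: acetic anhydride, CC(=O)OC(C)=O (acetyl group held only in 5 and 6, lost again on hydrolysis)
Why: Perkin condensation (Oglialoro variant), in which Et3N enolises mixed anhydride 5, the enolate adds to the non-enolisable aldehyde 2, and elimination followed by hydrolysis of 6 should give the thermodynamically preferred E acid with the two aryl groups cis; no stereocentre is formed.

Step 4
Reactants: 7 (E)-2-(3,5-dimethoxy-4-pivaloyloxyphenyl)-3-(3-methoxy-4-triisopropylsilyloxyphenyl)acrylic acid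
Product: 8 (S)-2-(3,5-dimethoxy-4-pivaloyloxyphenyl)-3-(3-methoxy-4-triisopropylsilyloxyphenyl)propanoic acid
Conditions: H2 (4 atm), Ru(OAc)2[(R)-BINAP] (1 mol %, divalent ruthenium), MeOH, 25 °C
Reagents that add atoms: none
Why: Carboxylate-directed asymmetric hydrogenation of a trisubstituted α,β-unsaturated acid by a ruthenium BINAP dicarboxylate, in which the bound carboxylate holds the alkene on the metal and the (R)-ligand selects the face to which hydrogen adds, setting C2 as S; the aryl ester and the silyl ether are inert.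

Step 5
Reactants: 8 (S)-2-(3,5-dimethoxy-4-pivaloyloxyphenyl)-3-(3-methoxy-4-triisopropylsilyloxyphenyl)propanoic acid
Product: 9 (S)-2-(3,5-dimethoxy-4-pivaloyloxyphenyl)-3-(3-methoxy-4-triisopropylsilyloxyphenyl)propan-1-ol
Conditions: BH3·SMe2, THF, 0 °C to rt; MeOH quench
Reagents that add atoms: none
Why: Borane reduction of a carboxylic acid through its acyloxyborane is much faster than attack on the hindered aryl pivalate, and C2 is not enolised under these conditions.

Step 6
Reactants: 9 (S)-2-(3,5-dimethoxy-4-pivaloyloxyphenyl)-3-(3-methoxy-4-triisopropylsilyloxyphenyl)propan-1-ol, 10 di-tert-butyl dicarbonate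
Product: 11 tert-butyl (S)-2-(3,5-dimethoxy-4-pivaloyloxyphenyl)-3-(3-methoxy-4-triisopropylsilyloxyphenyl)propyl carbonate
Conditions: Boc2O, DMAP (cat.), CH2Cl2, 0 °C to rt
Reagents that add atoms: di-tert-butyl dicarbonate (10), CC(C)(C)OC(=O)OC(=O)OC(C)(C)C
Why: DMAP-catalysed O-tert-butoxycarbonylation of the only free hydroxyl group places the oxygen nucleophile for step 7 on the C3 oxygen.

Step 7
Reactants: 11 tert-butyl (S)-2-(3,5-dimethoxy-4-pivaloyloxyphenyl)-3-(3-methoxy-4-triisopropylsilyloxyphenyl)propyl carbonate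
Product: 14 trans-(4S,5S)-5-(3,5-dimethoxy-4-pivaloyloxyphenyl)-4-(3-methoxy-4-triisopropylsilyloxyphenyl)-1,3-dioxan-2-one, via benzylic cation 12 (not isolated), via tert-butoxydioxanylium ion 13 (not isolated)
Conditions: undivided cell, graphite anode, Pt cathode, constant current, 2.2 F/mol, Bu4NBF4 (0.1 M), 2,6-lutidine (2 equiv), HFIP (5 equiv), CH2Cl2, 0 °C
Reagents that add atoms: none
Why: Proposed new method: anodic electron transfer from ring A, the ring of lower oxidation potential because the para oxygen of ring B is acylated, should give a radical cation that loses the C1 proton to 2,6-lutidine and a second electron to form the para-silyloxy-stabilised benzylic cation 12, whose C1 is attacked by the carbonyl oxygen of the tethered tert-butyl carbonate to give 13, which sheds its tert-butyl group as isobutene; the closest known reactions are anodic or quinone-mediated benzylic C–H oxidation of para-alkoxyarenes with capture of the cation by oxygen nucleophiles (acetoxylation, lactonisation) and the closure of tert-butyl carbonates onto cationic carbon in halocarbonate cyclisations. The 1,3-dioxan-2-one ring closes in a 6-exo-trig mode with respect to the exocyclic C1=ring A bond of the quinone-methide-like cation. The new C1 stereocentre is controlled by C2: with the C2 hydrogen eclipsing the cation plane (least allylic 1,3-strain against the ortho hydrogen of ring A) the tether reaches C1 only from its own face through a chair with both aryl groups equatorial, which should give the trans (4S,5S) carbonate. The step needs site selectivity for the C1 hydrogen (secured by the acyl group on ring B and the para oxygen of ring A), capture faster than loss of the C2 proton to a stilbene (secured by the six-membered tether), and no over-oxidation (the benzylic oxygen of the product raises its potential and the charge is limited to about 2.2 F/mol).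

Step 8
Reactants: 14 trans-(4S,5S)-5-(3,5-dimethoxy-4-pivaloyloxyphenyl)-4-(3-methoxy-4-triisopropylsilyloxyphenyl)-1,3-dioxan-2-one
Product: 15 (1S,2S)-2-(4-hydroxy-3,5-dimethoxyphenyl)-1-(3-methoxy-4-triisopropylsilyloxyphenyl)propane-1,3-diol
Conditions: NaOMe (3 equiv), MeOH, 0 °C to rt; AcOH quench
Reagents that add atoms: none
Why: Base-mediated transesterification in which methoxide should open the unhindered cyclic carbonate first and then cleave the aryl pivalate while the bulky silyl ether stays, so that no para-phenoxide is present while C1 still carries a carbonate leaving group; only acyl–oxygen bonds break, so C1 and C2 are untouched.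

Step 9
Reactants: 15 (1S,2S)-2-(4-hydroxy-3,5-dimethoxyphenyl)-1-(3-methoxy-4-triisopropylsilyloxyphenyl)propane-1,3-diol
Product: 16 (1S,2S)-1-(4-hydroxy-3-methoxyphenyl)-2-(4-hydroxy-3,5-dimethoxyphenyl)propane-1,3-diol (CNP0148667.1)
Conditions: Bu4NF, AcOH (1:1), THF, 0 °C
Reagents that add atoms: none
Why: Fluoride cleavage of the aryl silyl ether; buffering with AcOH should keep the para-hydroxybenzylic alcohol from ionising to a quinone methide, so C1 keeps its configuration.

**Compound list**

1 | vanillin | COc1cc(C=O)ccc1O | starting material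
2 | 3-methoxy-4-(triisopropylsilyloxy)benzaldehyde | COc1cc(C=O)ccc1O[Si](C(C)C)(C(C)C)C(C)C | intermediate
3 | 4-hydroxy-3,5-dimethoxyphenylacetic acid | OC(=O)Cc1cc(OC)c(O)c(OC)c1 | starting material
4 | 2-(3,5-dimethoxy-4-pivaloyloxyphenyl)acetic acid | OC(=O)Cc1cc(OC)c(OC(=O)C(C)(C)C)c(OC)c1 | intermediate
5 | acetic 2-(3,5-dimethoxy-4-pivaloyloxyphenyl)acetic anhydride | CC(=O)OC(=O)Cc1cc(OC)c(OC(=O)C(C)(C)C)c(OC)c1 | intermediate (not isolated)
6 | acetic (E)-2-(3,5-dimethoxy-4-pivaloyloxyphenyl)-3-(3-methoxy-4-triisopropylsilyloxyphenyl)acrylic anhydride | CC(=O)OC(=O)/C(=C/c1ccc(O[Si](C(C)C)(C(C)C)C(C)C)c(OC)c1)c1cc(OC)c(OC(=O)C(C)(C)C)c(OC)c1 | intermediate (not isolated)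
7 | (E)-2-(3,5-dimethoxy-4-pivaloyloxyphenyl)-3-(3-methoxy-4-triisopropylsilyloxyphenyl)acrylic acid | OC(=O)/C(=C/c1ccc(O[Si](C(C)C)(C(C)C)C(C)C)c(OC)c1)c1cc(OC)c(OC(=O)C(C)(C)C)c(OC)c1 | intermediate
8 | (S)-2-(3,5-dimethoxy-4-pivaloyloxyphenyl)-3-(3-methoxy-4-triisopropylsilyloxyphenyl)propanoic acid | COc1cc(C[C@H](C(=O)O)c2cc(OC)c(OC(=O)C(C)(C)C)c(OC)c2)ccc1O[Si](C(C)C)(C(C)C)C(C)C | intermediate
9 | (S)-2-(3,5-dimethoxy-4-pivaloyloxyphenyl)-3-(3-methoxy-4-triisopropylsilyloxyphenyl)propan-1-ol | COc1cc(C[C@H](CO)c2cc(OC)c(OC(=O)C(C)(C)C)c(OC)c2)ccc1O[Si](C(C)C)(C(C)C)C(C)C | intermediate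
10 | di-tert-butyl dicarbonate | CC(C)(C)OC(=O)OC(=O)OC(C)(C)C | starting material
11 | tert-butyl (S)-2-(3,5-dimethoxy-4-pivaloyloxyphenyl)-3-(3-methoxy-4-triisopropylsilyloxyphenyl)propyl carbonate | COc1cc(C[C@H](COC(=O)OC(C)(C)C)c2cc(OC)c(OC(=O)C(C)(C)C)c(OC)c2)ccc1O[Si](C(C)C)(C(C)C)C(C)C | intermediate
12 | (S)-3-(tert-butoxycarbonyloxy)-2-(3,5-dimethoxy-4-pivaloyloxyphenyl)-1-(3-methoxy-4-triisopropylsilyloxyphenyl)propan-1-ylium (benzylic cation) | COc1cc([CH+][C@H](COC(=O)OC(C)(C)C)c2cc(OC)c(OC(=O)C(C)(C)C)c(OC)c2)ccc1O[Si](C(C)C)(C(C)C)C(C)C | intermediate (not isolated)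
13 | (4S,5S)-2-tert-butoxy-5-(3,5-dimethoxy-4-pivaloyloxyphenyl)-4-(3-methoxy-4-triisopropylsilyloxyphenyl)-1,3-dioxan-2-ylium | COc1cc([C@@H](OC(OC(C)(C)C)=[O+]C3)[C@H]3c2cc(OC)c(OC(=O)C(C)(C)C)c(OC)c2)ccc1O[Si](C(C)C)(C(C)C)C(C)C | intermediate (not isolated)
14 | trans-(4S,5S)-5-(3,5-dimethoxy-4-pivaloyloxyphenyl)-4-(3-methoxy-4-triisopropylsilyloxyphenyl)-1,3-dioxan-2-one | COc1cc([C@@H](OC(=O)OC3)[C@H]3c2cc(OC)c(OC(=O)C(C)(C)C)c(OC)c2)ccc1O[Si](C(C)C)(C(C)C)C(C)C | intermediate
15 | (1S,2S)-2-(4-hydroxy-3,5-dimethoxyphenyl)-1-(3-methoxy-4-triisopropylsilyloxyphenyl)propane-1,3-diol | COc1cc([C@@H](O)[C@H](CO)c2cc(OC)c(O)c(OC)c2)ccc1O[Si](C(C)C)(C(C)C)C(C)C | intermediate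
16 | (1S,2S)-1-(4-hydroxy-3-methoxyphenyl)-2-(4-hydroxy-3,5-dimethoxyphenyl)propane-1,3-diol | COc1cc([C@@H](O)[C@H](CO)c2cc(OC)c(O)c(OC)c2)ccc1O | target

**Step count**

Total step count: 9. Longest linear sequence: 8 steps (step 1 or step 2, then steps 3 to 9).

**Steps most likely to fail**

1. Step 7 (proposed new method). The benzylic cation may lose the C2 proton to give a stilbene instead of being captured. The silyl ether may be lost from the cation, leading to over-oxidation of the freed phenol. The ring closure may show poor facial selectivity.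
Fallback (known chemistry, sets out from 2 and 4, comes back at 15): the C1–O bond and both stereocentres are made by an auxiliary-controlled anti-aldol addition instead of C–H oxidation. Acid 4 is coupled with (S)-4-benzyl-2-oxazolidinone (DCC, DMAP, CH2Cl2) to give the N-acyl oxazolidinone F1. Its magnesium enolate (MgCl2 cat., Et3N, Me3SiCl, EtOAc, rt) adds to aldehyde 2 to give the O-trimethylsilyl anti-aldol adduct F2. The auxiliary antipode is chosen on the model of attack on the chelated enolate from the face away from the benzyl group. LiBH4 (THF, one equivalent of MeOH, 0 °C) removes the auxiliary to give the primary alcohol F3. NaOMe in MeOH then cleaves the trimethylsilyl ether and the pivalate to reach 15. Steps 3 to 8 are bypassed.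

2. Step 4. Enantiofacial selectivity on the α-aryl cinnamic acid may be insufficient or reversed, and the hindered trisubstituted alkene may be reduced slowly.
Fallback (sets out from 2 and 4, comes back at 9): the C2 stereocentre is set by auxiliary alkylation (Evans alkylation) instead of hydrogenation. Aldehyde 2 is reduced (NaBH4, MeOH, 0 °C) to the benzylic alcohol F4, which is converted (PBr3, Et2O, 0 °C) into the benzylic bromide F5, used at once. The sodium enolate of the N-acyl oxazolidinone F1 (made from 4 as described for step 7; NaN(SiMe3)2, THF, −78 °C) is alkylated with F5 on the face away from the auxiliary benzyl group to give the alkylated imide F6. LiBH4 (THF, one equivalent of MeOH, 0 °C) releases alcohol 9 and the auxiliary. Steps 3 to 5 are bypassed.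

3. Step 8. Methoxide may cleave the aryl silyl ether before the benzylic carbonate is opened, which would allow expulsion of the C1 oxygen through a quinone methide and scramble C1. Methanolysis of the hindered pivalate may also be sluggish.
Fallback (sets out from 14, comes back at 15): reductive instead of solvolytic cleavage. LiAlH4 in THF at 0 °C should reduce the cyclic carbonate to the diol and the pivalate to the phenol without an alkoxide medium, leaving the silyl ether in place; no new compound is made (F0).

**Further compounds**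

F1 | step 7 | (S)-4-benzyl-3-[2-(3,5-dimethoxy-4-pivaloyloxyphenyl)acetyl]oxazolidin-2-one | O=C(Cc1cc(OC)c(OC(=O)C(C)(C)C)c(OC)c1)N1[C@@H](Cc2ccccc2)COC1=O
F2 | step 7 | (S)-4-benzyl-3-[(2R,3S)-2-(3,5-dimethoxy-4-pivaloyloxyphenyl)-3-(3-methoxy-4-triisopropylsilyloxyphenyl)-3-(trimethylsilyloxy)propanoyl]oxazolidin-2-one | COc1cc([C@@H](O[Si](C)(C)C)[C@H](C(=O)N3[C@@H](Cc4ccccc4)COC3=O)c2cc(OC)c(OC(=O)C(C)(C)C)c(OC)c2)ccc1O[Si](C(C)C)(C(C)C)C(C)C
F3 | step 7 | (2S,3S)-2-(3,5-dimethoxy-4-pivaloyloxyphenyl)-3-(3-methoxy-4-triisopropylsilyloxyphenyl)-3-(trimethylsilyloxy)propan-1-ol | COc1cc([C@@H](O[Si](C)(C)C)[C@H](CO)c2cc(OC)c(OC(=O)C(C)(C)C)c(OC)c2)ccc1O[Si](C(C)C)(C(C)C)C(C)C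
F4 | step 4 | [3-methoxy-4-(triisopropylsilyloxy)phenyl]methanol | COc1cc(CO)ccc1O[Si](C(C)C)(C(C)C)C(C)C
F5 | step 4 | 4-(bromomethyl)-2-methoxy-1-(triisopropylsilyloxy)benzene | COc1cc(CBr)ccc1O[Si](C(C)C)(C(C)C)C(C)C
F6 | step 4 | (S)-4-benzyl-3-[(S)-2-(3,5-dimethoxy-4-pivaloyloxyphenyl)-3-(3-methoxy-4-triisopropylsilyloxyphenyl)propanoyl]oxazolidin-2-one | COc1cc(C[C@H](C(=O)N3[C@@H](Cc4ccccc4)COC3=O)c2cc(OC)c(OC(=O)C(C)(C)C)c(OC)c2)ccc1O[Si](C(C)C)(C(C)C)C(C)C
F0 | step 8 | none | none
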